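**Retrosynthetic overview**
1. Endgame: the ring senecioate goes on last by Mitsunobu inversion; the oxirane comes from hydroxyl-directed epoxidation of a 2-methylcyclohex-2-enol (ketone reduced, later re-oxidised); the 1,1-disubstituted alkene comes from methylenation of a side-chain ketone.
2. Key disconnection: the carbocycle is cut at the CH2–CH(oxirane) bond and at the CH(O-acyl)–CH(side chain) bond, a Diels–Alder reaction of (1Z)-1-(TBSO)-3-methyl-2-(TESO)buta-1,3-diene with (4R)-4-hydroxy-7-methylocta-1,6-dien-3-one that brings all fifteen skeletal carbons together.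
3. Enabling feature: the side-chain carbinol CH–O is bonded directly to the methylene-bearing sp2 carbon on the ring CH; with that carbon as C=O the side chain is an α'-hydroxy vinyl ketone whose OH···O=C bond activates it and differentiates its faces, and the ring's adjacent C=O/CH–O pair next to the C-methyl carbon is the enediol diether of the diene.
4. Stereochemical relay: one bought stereocentre (methyl (R)-glycidate, which becomes the side-chain carbinol) sets both new ring stereocentres in the cycloaddition; these steer the ketone reduction, the resulting alcohol directs the epoxidation, and the ring carbinol is inverted at the end.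
5. Ring order: cyclohexene first (step 7), oxirane second (step 12).

Key step: step 7

Remark: soft enolisation of 10 is assumed to give mainly the (1Z) dienyl ether; the (1E) isomer, with OTBS inside the s-cis diene, should not cycloadd at a useful rate.

**Step 1**
Reactants: 1 methyl (2R)-oxirane-2-carboxylate (methyl (R)-glycidate); 2 (2-methylprop-1-en-1-yl)magnesium bromide
Product: 3 methyl (2R)-2-hydroxy-5-methylhex-4-enoate
Conditions: CuBr·SMe2 (10 mol %), THF, −78 to −40 °C
Reagents that add atoms: none
Why: Copper-catalysed SN2 opening of the glycidic ester at its unsubstituted carbon by the alkenyl Grignard reagent leaves the stereocentre untouched, so the (R) configuration of 1 becomes that of the carbinol.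

**Step 2**
Reactants: 3 methyl (2R)-2-hydroxy-5-methylhex-4-enoate
Product: 4 (2R)-2-hydroxy-N-methoxy-N,5-dimethylhex-4-enamide
Conditions: MeNH(OMe)·HCl, i-PrMgCl, THF, −20 to 0 °C
Reagents that add atoms: N,O-dimethylhydroxylamine hydrochloride, CNOC.Cl
Why: Weinreb amidation of the ester by the magnesium amide formed in the flask; the α-hydroxy ester should react as its magnesium alkoxide without loss of configuration.

**Step 3**
Reactants: 4 (2R)-2-hydroxy-N-methoxy-N,5-dimethylhex-4-enamide; 5 vinylmagnesium bromide
Product: 6 (4R)-4-hydroxy-7-methylocta-1,6-dien-3-one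
Conditions: vinylMgBr (3 equiv), THF, −78 to 0 °C, cold aqueous quench
Reagents that add atoms: none
Why: Weinreb ketone synthesis, in which the first equivalent of Grignard reagent only deprotonates the hydroxyl and the chelated tetrahedral adduct stops at mono-addition; the cold quench should limit conjugate addition of the released amine.

**Step 4**
Reactants: 7 2-[(tert-butyldimethylsilyl)oxy]acetaldehyde; 8 prop-1-en-2-ylmagnesium bromide
Product: 9 1-[(tert-butyldimethylsilyl)oxy]-3-methylbut-3-en-2-ol (racemic)
Conditions: THF, −78 °C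
Reagents that add atoms: none
Why: 1,2-Addition of an alkenyl Grignard reagent to an α-silyloxy aldehyde; the new stereocentre is removed in step 5, so no control is needed.

**Step 5**
Reactants: 9 1-[(tert-butyldimethylsilyl)oxy]-3-methylbut-3-en-2-ol
Product: 10 1-[(tert-butyldimethylsilyl)oxy]-3-methylbut-3-en-2-one
Conditions: Dess–Martin periodinane, CH2Cl2, 0 °C to rt
Reagents that add atoms: none
Why: Dess–Martin oxidation of a secondary allylic alcohol under near-neutral conditions that spare the silyl ether.

**Step 6**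
Reactants: 10 1-[(tert-butyldimethylsilyl)oxy]-3-methylbut-3-en-2-one
Product: 11 (1Z)-1-[(tert-butyldimethylsilyl)oxy]-3-methyl-2-[(triethylsilyl)oxy]buta-1,3-diene
Conditions: TESOTf, Et3N, CH2Cl2, −78 to 0 °C
Reagents that add atoms: triethylsilyl trifluoromethanesulfonate, CC[Si](CC)(CC)OS(=O)(=O)C(F)(F)F
Why: Soft enolisation (silyl triflate, tertiary amine) at the only α-CH2 of the ketone, expected to give the (Z) enediol diether with the two silyloxy groups cis and OTBS on the outside of the diene.

**Step 7**
Reactants: 11 (1Z)-1-[(tert-butyldimethylsilyl)oxy]-3-methyl-2-[(triethylsilyl)oxy]buta-1,3-diene; 6 (4R)-4-hydroxy-7-methylocta-1,6-dien-3-one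
Product: 12 (2R)-1-[(1R,2R)-2-[(tert-butyldimethylsilyl)oxy]-4-methyl-3-[(triethylsilyl)oxy]cyclohex-3-en-1-yl]-2-hydroxy-5-methylhex-4-en-1-one (acyl and OTBS cis on the ring)
Conditions: toluene (1 M), 0 °C to rt
Reagents that add atoms: none
Why: Thermal, concerted but asynchronous normal-demand Diels–Alder reaction of the internally hydrogen-bonded α'-hydroxy vinyl ketone 6 with the electron-rich diene 11; the closest known type is the cycloaddition of chiral α'-hydroxy enone dienophiles with oxygenated acyclic dienes. The cyclohexene is the only ring closed, by an intermolecular suprafacial [4π+2π] closure that joins the unsubstituted diene CH2 terminus to the enone β-carbon and the OTBS-bearing terminus to the enone α-carbon. The acyl-bearing ring stereocentre is controlled by the side-chain carbinol: the O–H···O=C bond holds the s-cis enone and the carbinol in one plane, the prenyl CH2 covers one face, and the diene adds to the other, which for the (R)-carbinol is the face leading to the ring configuration of the target. The OTBS-bearing stereocentre follows from the endo transition state together with the (Z) enol ether geometry, which places OTBS cis to the acyl group. The step needs ortho regioselectivity, which the 1-silyloxy group (largest HOMO coefficient at the remote CH2 terminus), the 3-methyl group and the lower hindrance of the CH2 terminus should secure against the opposing 2-silyloxy group. It also needs the enone to react only as the 2π partner, which its hydrogen-bond activation should ensure.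

**Step 8**
Reactants: 12 the cycloadduct
Product: 13 (2R)-1-[(1R,2R)-2-[(tert-butyldimethylsilyl)oxy]-4-methyl-3-[(triethylsilyl)oxy]cyclohex-3-en-1-yl]-5-methyl-1-oxohex-4-en-2-yl 3-methylbut-2-enoate
Conditions: 3-methylbut-2-enoyl chloride, pyridine, DMAP (cat.), CH2Cl2, 0 °C
Reagents that add atoms: 3-methylbut-2-enoyl chloride, CC(C)=CC(=O)Cl
Why: DMAP-catalysed acylation of the secondary α-hydroxy ketone with retention at the carbinol; pyridine is too weak a base to deconjugate the senecioyl unit through a vinylketene or to epimerise the α-centres.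

**Step 9**
Reactants: 13 the keto ester
Product: 14 (3R)-2-[(1S,2R)-2-[(tert-butyldimethylsilyl)oxy]-4-methyl-3-[(triethylsilyl)oxy]cyclohex-3-en-1-yl]-6-methylhepta-1,5-dien-3-yl 3-methylbut-2-enoate
Conditions: Tebbe reagent (1.2 equiv), pyridine (cat.), THF/toluene, −40 to 0 °C
Reagents that add atoms: Tebbe reagent, C[Al-]1(C)C[Ti](C2C=CC=C2)(C2C=CC=C2)[Cl+]1
Why: Tebbe methylenation (titanium methylidene [2+2]/retro-[2+2]) is non-basic, so the two α-CH centres are not enolised, and at low temperature a ketone should react before the conjugated ester, while the silyl enol ether masks the ring carbonyl.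

**Step 10**
Reactants: 14 the silyl enol ether
Product: 15 (3R)-2-[(1S,2R)-2-[(tert-butyldimethylsilyl)oxy]-4-methyl-3-oxocyclohex-4-en-1-yl]-6-methylhepta-1,5-dien-3-yl 3-methylbut-2-enoate
Conditions: Pd(OAc)2 (1.1 equiv), MeCN, rt
Reagents that add atoms: none
Why: Saegusa–Ito oxidation, in which the palladium(II) enolate formed from the triethylsilyl enol ether undergoes β-hydride elimination toward the ring CH2 to give the endocyclic 2-methyl enone; the allylic OTBS ether is not an enol ether and stays.

**Step 11**
Reactants: 15 the enone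
Product: 16 (3R)-2-[(1S,2R,3S)-2-[(tert-butyldimethylsilyl)oxy]-3-hydroxy-4-methylcyclohex-4-en-1-yl]-6-methylhepta-1,5-dien-3-yl 3-methylbut-2-enoate
Conditions: NaBH4, CeCl3·7H2O, MeOH, −78 °C
Reagents that add atoms: none
Why: Luche 1,2-reduction, in which axial hydride delivery anti to the pseudoaxial OTBS group and to the side chain should place the new hydroxyl cis to both, on the face where the oxirane is needed (direct alkaline epoxidation of 15 would be expected to add anti to the side chain, hence this detour).

**Step 12**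
Reactants: 16 the allylic alcohol
Product: 17 (3R)-2-[(1R,2R,3R,4S,6S)-3-[(tert-butyldimethylsilyl)oxy]-2-hydroxy-1-methyl-7-oxabicyclo[4.1.0]heptan-4-yl]-6-methylhepta-1,5-dien-3-yl 3-methylbut-2-enoate
Conditions: VO(acac)2 (5 mol %), t-BuOOH, CH2Cl2, 0 °C to rt
Reagents that add atoms: tert-butyl hydroperoxide, CC(C)(C)OO
Why: Vanadium-catalysed hydroxyl-directed epoxidation transfers the peroxide oxygen to the alkene face syn to the allylic OH, which sets both oxirane carbons on the face of the side chain, while the alkenes that lack a directing hydroxyl are left alone.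

**Step 13**
Reactants: 17 the epoxy alcohol
Product: 18 (3R)-2-[(1S,3R,4S,6S)-3-[(tert-butyldimethylsilyl)oxy]-1-methyl-2-oxo-7-oxabicyclo[4.1.0]heptan-4-yl]-6-methylhepta-1,5-dien-3-yl 3-methylbut-2-enoate
Conditions: Dess–Martin periodinane, CH2Cl2, rt
Reagents that add atoms: none
Why: Dess–Martin oxidation of the secondary alcohol to the ketone under conditions that should neither open the oxirane nor epimerise the silyloxy-bearing α-carbon.

**Step 14**
Reactants: 18 the silyloxy epoxy ketone
Product: 19 (3R)-2-[(1S,3R,4S,6S)-3-hydroxy-1-methyl-2-oxo-7-oxabicyclo[4.1.0]heptan-4-yl]-6-methylhepta-1,5-dien-3-yl 3-methylbut-2-enoate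
Conditions: HF·pyridine, THF, 0 °C to rt
Reagents that add atoms: none
Why: Fluoride-driven Si–O cleavage under buffered acidic conditions avoids the base-induced epimerisation or α-ketol shift of the product, and an oxirane next to a carbonyl group is deactivated toward acid opening.

**Step 15**
Reactants: 19 the α-hydroxy epoxy ketone
Product: 20 (3R)-6-methyl-2-[(1S,3S,4S,6S)-1-methyl-3-[(3-methylbut-2-enoyl)oxy]-2-oxo-7-oxabicyclo[4.1.0]heptan-4-yl]hepta-1,5-dien-3-yl 3-methylbut-2-enoate (CNP0140369.1)
Conditions: PPh3, DIAD, 3-methylbut-2-enoic acid, toluene, 0 °C to rt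
Reagents that add atoms: 3-methylbut-2-enoic acid, CC(C)=CC(=O)O
Why: Mitsunobu esterification, in which the carboxylate displaces the alkoxyphosphonium group by SN2 at the carbinol next to the ketone, entering on the face opposite the side chain, so the ring ester ends up trans to the side chain as in the target.

**Compound list**
1 | methyl (2R)-oxirane-2-carboxylate | COC(=O)[C@H]1CO1 | starting material
2 | (2-methylprop-1-en-1-yl)magnesium bromide | CC(C)=C[Mg]Br | starting material
3 | methyl (2R)-2-hydroxy-5-methylhex-4-enoate | COC(=O)[C@H](O)CC=C(C)C | intermediate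
4 | (2R)-2-hydroxy-N-methoxy-N,5-dimethylhex-4-enamide | CON(C)C(=O)[C@H](O)CC=C(C)C | intermediate
5 | vinylmagnesium bromide | C=C[Mg]Br | starting material
6 | (4R)-4-hydroxy-7-methylocta-1,6-dien-3-one | C=CC(=O)[C@H](O)CC=C(C)C | intermediate
7 | 2-[(tert-butyldimethylsilyl)oxy]acetaldehyde | CC(C)(C)[Si](C)(C)OCC=O | starting material
8 | prop-1-en-2-ylmagnesium bromide | CC(=C)[Mg]Br | starting material
9 | 1-[(tert-butyldimethylsilyl)oxy]-3-methylbut-3-en-2-ol (racemic) | CC(=C)C(O)CO[Si](C)(C)C(C)(C)C | intermediate
10 | 1-[(tert-butyldimethylsilyl)oxy]-3-methylbut-3-en-2-one | CC(=C)C(=O)CO[Si](C)(C)C(C)(C)C | intermediate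
11 | (1Z)-1-[(tert-butyldimethylsilyl)oxy]-3-methyl-2-[(triethylsilyl)oxy]buta-1,3-diene | C=C(C)/C(O[Si](CC)(CC)CC)=C/O[Si](C)(C)C(C)(C)C | intermediate
12 | (2R)-1-[(1R,2R)-2-[(tert-butyldimethylsilyl)oxy]-4-methyl-3-[(triethylsilyl)oxy]cyclohex-3-en-1-yl]-2-hydroxy-5-methylhex-4-en-1-one | O=C([C@@H](CC=C(C)C)O)[C@@H]1CCC(C)=C(O[Si](CC)(CC)CC)[C@@H]1O[Si](C)(C)C(C)(C)C | intermediate
13 | (2R)-1-[(1R,2R)-2-[(tert-butyldimethylsilyl)oxy]-4-methyl-3-[(triethylsilyl)oxy]cyclohex-3-en-1-yl]-5-methyl-1-oxohex-4-en-2-yl 3-methylbut-2-enoate | O=C([C@@H](CC=C(C)C)OC(=O)C=C(C)C)[C@@H]1CCC(C)=C(O[Si](CC)(CC)CC)[C@@H]1O[Si](C)(C)C(C)(C)C | intermediate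
14 | (3R)-2-[(1S,2R)-2-[(tert-butyldimethylsilyl)oxy]-4-methyl-3-[(triethylsilyl)oxy]cyclohex-3-en-1-yl]-6-methylhepta-1,5-dien-3-yl 3-methylbut-2-enoate | C=C([C@@H](CC=C(C)C)OC(=O)C=C(C)C)[C@@H]1CCC(C)=C(O[Si](CC)(CC)CC)[C@@H]1O[Si](C)(C)C(C)(C)C | intermediate
15 | (3R)-2-[(1S,2R)-2-[(tert-butyldimethylsilyl)oxy]-4-methyl-3-oxocyclohex-4-en-1-yl]-6-methylhepta-1,5-dien-3-yl 3-methylbut-2-enoate | C=C([C@@H](CC=C(C)C)OC(=O)C=C(C)C)[C@@H]1CC=C(C)C(=O)[C@@H]1O[Si](C)(C)C(C)(C)C | intermediate
16 | (3R)-2-[(1S,2R,3S)-2-[(tert-butyldimethylsilyl)oxy]-3-hydroxy-4-methylcyclohex-4-en-1-yl]-6-methylhepta-1,5-dien-3-yl 3-methylbut-2-enoate | C=C([C@@H](CC=C(C)C)OC(=O)C=C(C)C)[C@@H]1CC=C(C)[C@H](O)[C@@H]1O[Si](C)(C)C(C)(C)C | intermediate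
17 | (3R)-2-[(1R,2R,3R,4S,6S)-3-[(tert-butyldimethylsilyl)oxy]-2-hydroxy-1-methyl-7-oxabicyclo[4.1.0]heptan-4-yl]-6-methylhepta-1,5-dien-3-yl 3-methylbut-2-enoate | C=C([C@@H](CC=C(C)C)OC(=O)C=C(C)C)[C@@H]1C[C@@H]2O[C@]2(C)[C@H](O)[C@@H]1O[Si](C)(C)C(C)(C)C | intermediate
18 | (3R)-2-[(1S,3R,4S,6S)-3-[(tert-butyldimethylsilyl)oxy]-1-methyl-2-oxo-7-oxabicyclo[4.1.0]heptan-4-yl]-6-methylhepta-1,5-dien-3-yl 3-methylbut-2-enoate | C=C([C@@H](CC=C(C)C)OC(=O)C=C(C)C)[C@@H]1C[C@@H]2O[C@]2(C)C(=O)[C@@H]1O[Si](C)(C)C(C)(C)C | intermediate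
19 | (3R)-2-[(1S,3R,4S,6S)-3-hydroxy-1-methyl-2-oxo-7-oxabicyclo[4.1.0]heptan-4-yl]-6-methylhepta-1,5-dien-3-yl 3-methylbut-2-enoate | C=C([C@@H](CC=C(C)C)OC(=O)C=C(C)C)[C@@H]1C[C@@H]2O[C@]2(C)C(=O)[C@@H]1O | intermediate
20 | (3R)-6-methyl-2-[(1S,3S,4S,6S)-1-methyl-3-[(3-methylbut-2-enoyl)oxy]-2-oxo-7-oxabicyclo[4.1.0]heptan-4-yl]hepta-1,5-dien-3-yl 3-methylbut-2-enoate | C=C([C@@H](CC=C(C)C)OC(=O)C=C(C)C)[C@@H]1C[C@@H]2O[C@]2(C)C(=O)[C@H]1OC(=O)C=C(C)C | target

**Step count and risks**
Total steps: 15. Longest linear sequence: 12 (steps 1–3 and 7–15); steps 4–6 form the convergent diene branch.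

Steps most likely to fail:

Step 7. The controlling stereocentre of 6 carries only a primary alkyl group, so face discrimination in the hydrogen-bonded dienophile may be modest; the 2-silyloxy group may also erode ortho regioselectivity, and the free hydroxyl may desilylate the diene. The fallback replaces substrate control by catalyst control. It sets out from 6, which is acylated (3-methylbut-2-enoyl chloride, pyridine, DMAP) to (4R)-7-methyl-3-oxoocta-1,6-dien-4-yl 3-methylbut-2-enoate F1. F1 is then combined with diene 11 under a chiral oxazaborolidinium Lewis acid, in the catalyst enantiomer matched to the required enone face, which binds the ketone, sharpens ortho selectivity and overrides the weak substrate bias. This gives 13 directly, where it rejoins the route before step 9.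

Step 9. The hindered α-acyloxy ketone may react slowly, so that methylenation of the ester carbonyl, titanium enolate formation with epimerisation, or cleavage of the silyl enol ether by the aluminium by-product competes. The fallback removes the competing ester by changing the order. It sets out from 12, whose free α-hydroxy ketone is methylenated with dimethyltitanocene (excess, toluene/THF, 65 °C; the hydroxyl is carried as its titanium alkoxide) to (3R)-2-[(1S,2R)-2-[(tert-butyldimethylsilyl)oxy]-4-methyl-3-[(triethylsilyl)oxy]cyclohex-3-en-1-yl]-6-methylhepta-1,5-dien-3-ol F2. Acylation of F2 with 3-methylbut-2-enoyl chloride and pyridine then returns to the route at 14.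

Step 15. Activation of the hindered carbinol, flanked by the ketone and the branched side chain, may be slow; elimination, esterification with retention through an acyloxyphosphonium species, or epimerisation by the basic betaine may then take over. The fallback separates activation from displacement. It sets out from 19, which is converted (Tf2O, pyridine, CH2Cl2, −30 °C) into (3R)-6-methyl-2-[(1S,3R,4S,6S)-1-methyl-2-oxo-3-[(trifluoromethanesulfonyl)oxy]-7-oxabicyclo[4.1.0]heptan-4-yl]hepta-1,5-dien-3-yl 3-methylbut-2-enoate F3. SN2 displacement of F3 with caesium 3-methylbut-2-enoate and 18-crown-6 in toluene, with inversion at the α-keto carbon, arrives at 20.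

**Further compounds**
F1 | step 7 | (4R)-7-methyl-3-oxoocta-1,6-dien-4-yl 3-methylbut-2-enoate | C=CC(=O)[C@H](OC(=O)C=C(C)C)CC=C(C)C
F2 | step 9 | (3R)-2-[(1S,2R)-2-[(tert-butyldimethylsilyl)oxy]-4-methyl-3-[(triethylsilyl)oxy]cyclohex-3-en-1-yl]-6-methylhepta-1,5-dien-3-ol | C=C([C@@H](CC=C(C)C)O)[C@@H]1CCC(C)=C(O[Si](CC)(CC)CC)[C@@H]1O[Si](C)(C)C(C)(C)C
F3 | step 15 | (3R)-6-methyl-2-[(1S,3R,4S,6S)-1-methyl-2-oxo-3-[(trifluoromethanesulfonyl)oxy]-7-oxabicyclo[4.1.0]heptan-4-yl]hepta-1,5-dien-3-yl 3-methylbut-2-enoate | C=C([C@@H](CC=C(C)C)OC(=O)C=C(C)C)[C@@H]1C[C@@H]2O[C@]2(C)C(=O)[C@@H]1OS(=O)(=O)C(F)(F)F
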